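Count amounts of substrate, target and dormant form as fractions of the substrate charged. The flask and the two earlier runs differ in their substrate charge.

| setting | north-west | north-east | flask |
|---|---|---|---|
| substrate | 0.23 M | 0.35 M | 0.47 M |
| partner | 0.705 M | 0.705 M | 0.705 M |
| remark | run made earlier | run made earlier |  |
| time |  |  | 4.0 min |

| run | time / min | intermediate / % | substrate / % | side product / % | target / % |
|---|---|---|---|---|---|
| north-west | 0.417 | 0 | 87 | 0 | 4 |
| north-west | 0.667 | 0 | 79 | 0 | 10 |
| north-west | 1.33 | 3 | 70 | 0 | 18 |
| north-west | 2.50 | 0 | 55 | 1 | 28 |
| north-west | 5.00 | 0 | 37 | 2 | 37 |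
| north-east | 0.417 | 6 | 88 | 0 | 4 |
| north-east | 0.667 | 3 | 82 | 2 | 7 |
| north-east | 1.33 | 1 | 69 | 0 | 19 |
| north-east | 2.50 | 2 | 55 | 0 | 24 |
| north-east | 5.00 | 0 | 42 | 0 | 39 |

(scatter of a reading: 2 percentage points)

1. the species that holds most of what was charged as substrate, at 4.0 min (substrate / intermediate / target / side product)
2. the largest share itself, whichever of these holds it, in percent of the substrate charged

- the numbers in the tables scatter by 2 percentage points (one standard deviation)
- a reading or a percentage of substrate is of its free form alone

Take the north-east run, the nearest in charge, and subtract target from free substrate at its last two readings: 31 percentage points at 2.50 min, then 3 points at 5.00 min. Interpolate linearly to 4.0 min, and my reckoning gives 14 points. Call this the lead: free substrate minus target, with a tie as its zero. It stands above the 2 points scatter of a reading, so expect substrate ahead of target in the flask.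

The forecast says substrate, at 47%: "Substrate stays ahead of target by over 10 points, so it holds the largest share."

The flask gives substrate at 44.9%, with target at 31.2%. Its lead is therefore 14 points, against the 14 points reckoned.

    substrate + partner → intermediate + by-product (k = 0.00460 L mol⁻¹ s⁻¹)
    intermediate → target (k = 0.110 s⁻¹)
    partner → decomposed reagent (k = 0.00250 s⁻¹)
    substrate ⇌ dormant form (K = 0.640, k = 0.00210 s⁻¹)
    target + by-product → side product (k = 0.00370 L mol⁻¹ s⁻¹)

Dormant form holds 21.3% of this flask at 4.00 min and stands outside the lead. Now take the neighbour charged with 1.8 M of partner, its substrate charge and time held as in the flask. At 4.00 min it has 21.1% substrate and 56.1% target, so target holds most, and the lead has crossed zero to −35 points.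

(The data were computed for an exercise; the scatter is artificial.)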